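**Assumption (one line):** compounds 1, 3, 8 and 18 are taken as purchasable, and the (R)-ligand in step 2 is assigned to the 4R lactone by analogy with simpler coumarins; the sense must be confirmed on the first run.

Numbering used throughout: butyl chain C1–C4 (C1 = diaryl methine, C4 = benzylic CH2); ring A = phloroglucinol ring (C1′ on C1, acyl on C3′); ring B = 4-hydroxyphenyl on C1; ring C = 4-hydroxyphenyl on C4; ring D = 4-methoxyphenyl of the acyl chain. The target 22 is (1R,2S,3R).

## The problem

The target is an open-chain lignan–dihydrochalcone conjugate: ring A and ring B sit on C1, methyl groups on C2 and C3, ring C on C4, and ring A also carries the 3-(4-methoxyphenyl)propanoyl group. No ring holds the three contiguous stereocenters, and C2 and C3 bear only methyl groups, so the finished chain offers neither a conformational lock nor a functional handle. C2/C3 are the threo pair of a lignan; C1 is a diaryl methine whose two aryl groups differ only in oxygenation, and in the open chain it can feel C2 only through 1,2-induction. Ring A raises no regiochemical question, because the two free positions of a 1-alkylphloroglucinol are equivalent, but the C1–C1′ bond is a benzhydryl bond to a phloroglucinol and can reopen under strong acid (retro-Friedel–Crafts), which would scramble C1. The free polyphenol oxidises easily, the aryl ketone cannot pass hydride or organometallic steps, and the methyl ether of ring D rules out methyl protection of the five phenols. The feature the plan uses is that O2′ of ring A, C2′, C1′, C1, C2 and the methyl carbon on C2 are the six atoms of a latent 4-aryl-3,4-dihydrocoumarin (chroman-2-one) ring, the methyl carbon standing for the lactone carbonyl. In that ring C1 sits next to a lactone α-carbon (C2), ring B is forced pseudoaxial, and C3 can be made as the exocyclic β-carbon of an alkylidene lactone, so that C1, set by catalysis, can dictate C2 and C3 in one conjugate addition.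

## Retrosynthesis

**22 ⇒ 21.** The five phenolic O–H bonds are traced back to benzyl ethers. Benzyl is the only common phenol protection that comes off under neutral conditions and leaves the methyl ether of ring D, the ketone and the acid-labile C1–C1′ bond alone. The forward step is one hydrogenolysis.

**21 ⇒ 17 + 19 (and 17 ⇒ 16, 19 ⇒ 18).** The C3′–C(=O) bond is cut in the anionic sense: aryllithium 20 from bromide 17, and Weinreb amide 19 from acid chloride 18. A Friedel–Crafts acylation would be one step shorter, but it puts a Lewis acid on the benzhydryl–phloroglucinol bond. Acylating earlier would expose the ketone to the hydride steps. Because C3′ and C5′ of 16 are equivalent, bromination needs only mono-selectivity.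

**16 ⇒ 12 (through 15, 14, 13).** The methyl on C2 is raised to the carboxyl level and tied to O2′: the open chain 16 becomes the trans dihydrocoumarin 12. This is the step that turns an acyclic problem into a cyclic one with atoms the target already has. The alternative ring, a γ-butyrolactone through both methyl carbons, would need two carbonyl-to-methyl conversions and does not contain C1. Forward: LiAlH4 opening (13), benzylation of the freed phenol (14), tosylation (15), hydride displacement (16).

**12 ⇒ 7 + 8 (key disconnection).** The C3–C4 bond and the C2–H bond are cut: a 4-(benzyloxy)benzyl nucleophile (Grignard 9 from chloride 8) adds to the exocyclic carbon of the (E)-ethylidene lactone 7, then C2 is protonated. Cutting C2–C3 instead would need a lactone enolate and a secondary electrophile. Cutting C3–CH3 (methylcuprate onto a 2-arylethylidene lactone) would, by the same facial model, give the C3 epimer. The precursor 7 has one stereocenter and no ring C; the product has all three stereocenters and the whole lignan carbon skeleton. The forward reaction must attack anti to ring B and must beat 1,2-addition and γ-deprotonation.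

**7 ⇒ 4.** The C2=C3 double bond is cut as an aldol condensation of lactone 4 with acetaldehyde (aldol 5, mesylate 6). The forward step must give the E alkene and must not let the alkene slip into the ring.

**4 ⇒ 2 + 3 (and 2 ⇒ 1).** The C1–ring B bond is cut as a rhodium-catalysed asymmetric 1,4-addition of boronic acid 3 to coumarin 2. The other bond at C1 (C1–C1′, phenol plus cinnamate) is made under acid and is racemic. The chosen cut puts the one catalyst-controlled stereocenter at the very start on an achiral, flat substrate; 2 comes from 5,7-dihydroxycoumarin 1.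

## Roads not taken

**Alternative 1:** (the most obvious) Cut C1–C1′. Forward key step: oxidise the C2-symmetric bisphenol A2 to the quinone methide A3 and trap it with dihydrochalcone A1 in a Friedel–Crafts alkylation, as the presumed biosynthesis does. This is shorter by about five operations, and an allylic-strain model predicts the right sense at C1. What is unsecured is the size of that preference, because it rests on methyl versus sec-alkyl on a freely rotating C2. The union is also run on free polyphenols: A1 has two equivalent nucleophilic carbons, and the product still contains a para-hydroxybenzhydryl C–H that oxidises more easily than A2. C1 epimers would differ at one center of a flexible heptaphenol. The chosen plan pays the extra steps for a named control element at every stereocenter and for never handling an unprotected intermediate.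

**Alternative 2:** Cut C1–C1′, C1–C2 and C2–C3 one after another. Forward: iterative homologation of a benzylic boronic ester with chiral α-lithiated carbamates (1,2-metallate rearrangements) up to the secondary benzylic boronic ester A4, then stereoinvertive coupling of A4 with 2,4,6-tris(benzyloxy)phenyllithium. Each center is set by a separate stoichiometric chiral reagent. The C1 homologation needs a configurationally labile primary benzylic carbenoid. The last coupling asks a β-branched secondary boronate to form an ate complex with a di-ortho-substituted aryllithium, the worst steric case for that reaction. The end game after A4 would be the same as here, so nothing is saved.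

**Alternative 3:** Use the classical lignan lactone. Cut C1–C1′ in the conjugate sense: acid-mediated hydroarylation of the (E)-benzylidene butyrolactone A5 by phloroglucinol, then both carbonyl-level carbons to methyl. The ring holds C3, and attack anti to its benzyl group is predicted to give adduct A6, the C1 epimer of what is needed. Exchanging roles would mean adding a ring B nucleophile to a di-ortho-substituted, electron-rich arylidene, a poor acceptor. Two carbons (not one) must be taken from the carboxyl or carbinol level to methyl. In the dihydrocoumarin the same anti attack maps onto the natural configuration.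

Key step: step 5

## Route

Step 1
Reactants: 1 5,7-dihydroxycoumarin
Product: 2 5,7-bis(benzyloxy)coumarin
Conditions: BnBr (2.3 equiv), K2CO3, DMF, 50 °C
Reagents that add atoms: benzyl bromide, BrCc1ccccc1
Why: Williamson etherification of both phenols; the coumarin lactone is inert to carbonate, and benzyl is chosen because it can be removed at the end without touching the methyl ether of ring D.

Step 2
Reactants: 2 5,7-bis(benzyloxy)coumarin; 3 [4-(benzyloxy)phenyl]boronic acid
Product: 4 (4R)-5,7-bis(benzyloxy)-4-[4-(benzyloxy)phenyl]chroman-2-one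
Conditions: Rh(acac)(C2H4)2 (3 mol %), (R)-SEGPHOS (3.3 mol %), 3 (3 equiv), dioxane/H2O 10:1, 60 °C
Reagents that add atoms: none
Why: Hayashi–Miyaura asymmetric 1,4-addition to a coumarin (aryl transfer from boron to monovalent rhodium, insertion of C3=C4, hydrolysis of the oxa-π-allyl); the chiral bisphosphine alone sets C4 of the lactone (C1 of the target) as R.

Step 3
Reactants: 4 (4R)-5,7-bis(benzyloxy)-4-[4-(benzyloxy)phenyl]chroman-2-one
Product: 5 (4R)-5,7-bis(benzyloxy)-4-[4-(benzyloxy)phenyl]-3-(1-hydroxyethyl)chroman-2-one (epimers at C3 and at the carbinol carbon)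
Conditions: LiN(SiMe3)2 (1.05 equiv), THF, −78 °C; CH3CHO (3 equiv), −78 °C; AcOH quench at −78 °C
Reagents that add atoms: acetaldehyde, CC=O
Why: Aldol addition of the lithium enolate of a dihydrocoumarin; the cold quench keeps the aldolate from closing to a β-lactone with loss of the phenoxide, and the two new centers are removed in the next step so their ratio does not matter.

Step 4
Reactants: 5 (4R)-5,7-bis(benzyloxy)-4-[4-(benzyloxy)phenyl]-3-(1-hydroxyethyl)chroman-2-one
Product: 7 (3E,4R)-5,7-bis(benzyloxy)-4-[4-(benzyloxy)phenyl]-3-ethylidenechroman-2-one, via mesylate 6 (not isolated)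
Conditions: MsCl (1.5 equiv), Et3N (4 equiv), CH2Cl2, −20 to 0 °C
Reagents that add atoms: none
Why: Mesylation and E1cB elimination through the lactone enolate, which converges both carbinol epimers on the E alkene (methyl away from the carbonyl); the weak amine base and low temperature are chosen to spare the now acidic C4–H.

Step 5
Reactants: 7 (3E,4R)-5,7-bis(benzyloxy)-4-[4-(benzyloxy)phenyl]-3-ethylidenechroman-2-one; 8 4-(benzyloxy)benzyl chloride
Product: 12 (3S,4R)-5,7-bis(benzyloxy)-4-[4-(benzyloxy)phenyl]-3-[(2R)-1-[4-(benzyloxy)phenyl]propan-2-yl]chroman-2-one, via Grignard reagent 9 (not isolated), via silyl ketene acetal 10 (not isolated), via cis lactone 11 (not isolated)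
Conditions: 8, Mg, THF, 0 °C; then CuBr·SMe2 (20 mol %), Me3SiCl (2 equiv), 7, THF, −78 °C; aq. NH4Cl; then DBU (0.2 equiv), toluene, rt
Reagents that add atoms: none
Why: The benzylcopper species formed from 9 and monovalent copper adds 1,4 to the s-cis enoate of 7, and Me3SiCl traps the enolate as silyl ketene acetal 10, which blocks both ketene loss of the phenoxide and 1,2-attack on the aryl ester. The closest known reaction type is the copper-catalysed, chlorosilane-accelerated conjugate addition of Grignard reagents to α-alkylidene lactones. No ring is closed; the dihydrocoumarin ring already present is the control element. For C3 of the target: in 7 the E-methyl is syn to C4 of the lactone, so 1,3-allylic strain (reinforced by the peri 5-benzyloxy group) puts C4–H in the alkene plane and ring B pseudoaxial over one face of the exocyclic carbon; the benzyl group therefore enters anti to ring B, which with the E geometry gives the 3R configuration of the target. For C2 of the target: hydrolysis of 10 protonates the lactone α-carbon mainly anti to ring B (cis lactone 11), and DBU then equilibrates through the enolate to the trans-diaxial lactone 12, which avoids the gauche contact between the side chain and ring B; this is 2S of the target. The step needs face selectivity (secured by axial ring B), geometric purity of 7 (the Z isomer would invert C3), and 1,4-addition ahead of γ-deprotonation at C4 (secured by copper, Me3SiCl and −78 °C). C1 of the target is not touched, since C4–H is no longer acidic once the alkene is saturated.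

Step 6
Reactants: 12 (3S,4R)-5,7-bis(benzyloxy)-4-[4-(benzyloxy)phenyl]-3-[(2R)-1-[4-(benzyloxy)phenyl]propan-2-yl]chroman-2-one
Product: 13 (2S,3R)-2-[(R)-[2,4-bis(benzyloxy)-6-hydroxyphenyl][4-(benzyloxy)phenyl]methyl]-4-[4-(benzyloxy)phenyl]-3-methylbutan-1-ol
Conditions: LiAlH4, THF, 0 °C
Reagents that add atoms: none
Why: Hydride reduction of an aryl lactone to phenol plus primary alcohol; it is fast at 0 °C, so the α-center is reduced before it can epimerise.

Step 7
Reactants: 13 (2S,3R)-2-[(R)-[2,4-bis(benzyloxy)-6-hydroxyphenyl][4-(benzyloxy)phenyl]methyl]-4-[4-(benzyloxy)phenyl]-3-methylbutan-1-ol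
Product: 14 (2S,3R)-4-[4-(benzyloxy)phenyl]-2-[(R)-[4-(benzyloxy)phenyl][2,4,6-tris(benzyloxy)phenyl]methyl]-3-methylbutan-1-ol
Conditions: BnBr (1.1 equiv), K2CO3, acetone, reflux
Reagents that add atoms: benzyl bromide, BrCc1ccccc1
Why: Chemoselective Williamson etherification: carbonate deprotonates only the phenol, so the primary alcohol stays free; this also makes ring A symmetric again and removes the phenoxide that would otherwise close a chroman in step 9.

Step 8
Reactants: 14 (2S,3R)-4-[4-(benzyloxy)phenyl]-2-[(R)-[4-(benzyloxy)phenyl][2,4,6-tris(benzyloxy)phenyl]methyl]-3-methylbutan-1-ol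
Product: 15 (2S,3R)-4-[4-(benzyloxy)phenyl]-2-[(R)-[4-(benzyloxy)phenyl][2,4,6-tris(benzyloxy)phenyl]methyl]-3-methylbutyl 4-methylbenzenesulfonate
Conditions: TsCl, Et3N, DMAP (cat.), CH2Cl2, 0 °C to rt
Reagents that add atoms: p-toluenesulfonyl chloride, Cc1ccc(cc1)S(Cl)(=O)=O
Why: Standard sulfonylation of a primary alcohol; no stereocenter is involved.

Step 9
Reactants: 15 (2S,3R)-4-[4-(benzyloxy)phenyl]-2-[(R)-[4-(benzyloxy)phenyl][2,4,6-tris(benzyloxy)phenyl]methyl]-3-methylbutyl 4-methylbenzenesulfonate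
Product: 16 1,3,5-tris(benzyloxy)-2-[(1R,2S,3R)-1,4-bis[4-(benzyloxy)phenyl]-2,3-dimethylbutyl]benzene
Conditions: LiEt3BH (3 equiv), THF, 0 °C to rt
Reagents that add atoms: none
Why: SN2 displacement of a primary tosylate by hydride, the classical lignan way of turning CH2OH into CH3; the reaction is at a CH2 group, so C2 keeps its configuration.

Step 10
Reactants: 16 1,3,5-tris(benzyloxy)-2-[(1R,2S,3R)-1,4-bis[4-(benzyloxy)phenyl]-2,3-dimethylbutyl]benzene
Product: 17 1,3,5-tris(benzyloxy)-2-bromo-4-[(1R,2S,3R)-1,4-bis[4-(benzyloxy)phenyl]-2,3-dimethylbutyl]benzene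
Conditions: N-bromosuccinimide (1.0 equiv), CH2Cl2, −40 to 0 °C, dark
Reagents that add atoms: N-bromosuccinimide, O=C1CCC(=O)N1Br
Why: Electrophilic aromatic bromination; ring A with three alkoxy groups is far more reactive than the monoalkoxy rings B and C, its two free positions are equivalent, and one equivalent in the dark avoids both dibromination and radical attack at C1–H.

Step 11
Reactants: 18 3-(4-methoxyphenyl)propanoyl chloride
Product: 19 N-methoxy-3-(4-methoxyphenyl)-N-methylpropanamide
Conditions: MeNH(OMe)·HCl, Et3N (2.2 equiv), CH2Cl2, 0 °C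
Reagents that add atoms: N,O-dimethylhydroxylamine hydrochloride, CNOC.Cl
Why: Acylation of the hydroxylamine to the Weinreb amide, which stops an aryllithium at the ketone stage.

Step 12
Reactants: 17 1,3,5-tris(benzyloxy)-2-bromo-4-[(1R,2S,3R)-1,4-bis[4-(benzyloxy)phenyl]-2,3-dimethylbutyl]benzene; 19 N-methoxy-3-(4-methoxyphenyl)-N-methylpropanamide
Product: 21 1-[2,4,6-tris(benzyloxy)-3-[(1R,2S,3R)-1,4-bis[4-(benzyloxy)phenyl]-2,3-dimethylbutyl]phenyl]-3-(4-methoxyphenyl)propan-1-one, via aryllithium 20 (not isolated)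
Conditions: n-BuLi (1.05 equiv), THF, −78 °C; then 19, −78 to 0 °C; aq. NH4Cl
Reagents that add atoms: none
Why: Bromine–lithium exchange, which at −78 °C is faster than deprotonation of a benzylic OCH2, followed by the Weinreb ketone synthesis; the acyl group is brought in without any acid, so the C1–C1′ bond is not at risk.

Step 13
Reactants: 21 1-[2,4,6-tris(benzyloxy)-3-[(1R,2S,3R)-1,4-bis[4-(benzyloxy)phenyl]-2,3-dimethylbutyl]phenyl]-3-(4-methoxyphenyl)propan-1-one
Product: 22 1-[3-[(1R,2S,3R)-1,4-bis(4-hydroxyphenyl)-2,3-dimethylbutyl]-2,4,6-trihydroxyphenyl]-3-(4-methoxyphenyl)propan-1-one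
Conditions: H2 (1 atm), 10 % Pd/C, EtOAc/MeOH, rt, degassed work-up
Reagents that add atoms: none
Why: Hydrogenolysis of five benzyl ethers under neutral conditions; the hydrogen-bonded acylphloroglucinol ketone, the aryl methyl ether and the C–C bonds at C1 are not reduced under these conditions.

## Compound list

1 | 5,7-dihydroxycoumarin | O=C1C=Cc2c(O)cc(O)cc2O1 | starting material
2 | 5,7-bis(benzyloxy)coumarin | O=C1C=Cc2c(OCc3ccccc3)cc(OCc3ccccc3)cc2O1 | intermediate
3 | [4-(benzyloxy)phenyl]boronic acid | OB(O)c1ccc(OCc2ccccc2)cc1 | starting material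
4 | (4R)-5,7-bis(benzyloxy)-4-[4-(benzyloxy)phenyl]chroman-2-one | O=C1C[C@H](c2ccc(OCc3ccccc3)cc2)c2c(OCc3ccccc3)cc(OCc3ccccc3)cc2O1 | intermediate
5 | (4R)-5,7-bis(benzyloxy)-4-[4-(benzyloxy)phenyl]-3-(1-hydroxyethyl)chroman-2-one (epimers at C3 and carbinol carbon) | CC(O)C1C(=O)Oc2cc(OCc3ccccc3)cc(OCc3ccccc3)c2[C@H]1c1ccc(OCc2ccccc2)cc1 | intermediate
6 | 1-[(4R)-5,7-bis(benzyloxy)-4-[4-(benzyloxy)phenyl]-2-oxochroman-3-yl]ethyl methanesulfonate | CC(OS(C)(=O)=O)C1C(=O)Oc2cc(OCc3ccccc3)cc(OCc3ccccc3)c2[C@H]1c1ccc(OCc2ccccc2)cc1 | intermediate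
7 | (3E,4R)-5,7-bis(benzyloxy)-4-[4-(benzyloxy)phenyl]-3-ethylidenechroman-2-one | O=C1Oc2cc(OCc3ccccc3)cc(OCc3ccccc3)c2[C@@H](c2ccc(OCc3ccccc3)cc2)/C1=C\C | intermediate
8 | 4-(benzyloxy)benzyl chloride | ClCc1ccc(OCc2ccccc2)cc1 | starting material
9 | [4-(benzyloxy)benzyl]magnesium chloride | Cl[Mg]Cc1ccc(OCc2ccccc2)cc1 | intermediate
10 | (4R)-5,7-bis(benzyloxy)-4-[4-(benzyloxy)phenyl]-3-[(2R)-1-[4-(benzyloxy)phenyl]propan-2-yl]-2-(trimethylsilyloxy)-4H-chromene | C[Si](C)(C)OC1=C([C@H](C)Cc2ccc(OCc3ccccc3)cc2)[C@H](c2ccc(OCc3ccccc3)cc2)c2c(OCc3ccccc3)cc(OCc3ccccc3)cc2O1 | intermediate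
11 | (3R,4R)-5,7-bis(benzyloxy)-4-[4-(benzyloxy)phenyl]-3-[(2R)-1-[4-(benzyloxy)phenyl]propan-2-yl]chroman-2-one (cis) | O=C1Oc2cc(OCc3ccccc3)cc(OCc3ccccc3)c2[C@@H](c2ccc(OCc3ccccc3)cc2)[C@H]1[C@H](C)Cc1ccc(OCc2ccccc2)cc1 | intermediate
12 | (3S,4R)-5,7-bis(benzyloxy)-4-[4-(benzyloxy)phenyl]-3-[(2R)-1-[4-(benzyloxy)phenyl]propan-2-yl]chroman-2-one (trans) | O=C1Oc2cc(OCc3ccccc3)cc(OCc3ccccc3)c2[C@@H](c2ccc(OCc3ccccc3)cc2)[C@@H]1[C@H](C)Cc1ccc(OCc2ccccc2)cc1 | intermediate
13 | (2S,3R)-2-[(R)-[2,4-bis(benzyloxy)-6-hydroxyphenyl][4-(benzyloxy)phenyl]methyl]-4-[4-(benzyloxy)phenyl]-3-methylbutan-1-ol | Oc1cc(OCc2ccccc2)cc(OCc2ccccc2)c1[C@@H](c1ccc(OCc2ccccc2)cc1)[C@@H](CO)[C@H](C)Cc1ccc(OCc2ccccc2)cc1 | intermediate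
14 | (2S,3R)-4-[4-(benzyloxy)phenyl]-2-[(R)-[4-(benzyloxy)phenyl][2,4,6-tris(benzyloxy)phenyl]methyl]-3-methylbutan-1-ol | c1ccccc1COc1cc(OCc2ccccc2)cc(OCc2ccccc2)c1[C@@H](c1ccc(OCc2ccccc2)cc1)[C@@H](CO)[C@H](C)Cc1ccc(OCc2ccccc2)cc1 | intermediate
15 | (2S,3R)-4-[4-(benzyloxy)phenyl]-2-[(R)-[4-(benzyloxy)phenyl][2,4,6-tris(benzyloxy)phenyl]methyl]-3-methylbutyl 4-methylbenzenesulfonate | c1ccccc1COc1cc(OCc2ccccc2)cc(OCc2ccccc2)c1[C@@H](c1ccc(OCc2ccccc2)cc1)[C@@H](COS(=O)(=O)c1ccc(C)cc1)[C@H](C)Cc1ccc(OCc2ccccc2)cc1 | intermediate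
16 | 1,3,5-tris(benzyloxy)-2-[(1R,2S,3R)-1,4-bis[4-(benzyloxy)phenyl]-2,3-dimethylbutyl]benzene | c1ccccc1COc1cc(OCc2ccccc2)cc(OCc2ccccc2)c1[C@@H](c1ccc(OCc2ccccc2)cc1)[C@@H](C)[C@H](C)Cc1ccc(OCc2ccccc2)cc1 | intermediate
17 | 1,3,5-tris(benzyloxy)-2-bromo-4-[(1R,2S,3R)-1,4-bis[4-(benzyloxy)phenyl]-2,3-dimethylbutyl]benzene | c1ccccc1COc1c(Br)c(OCc2ccccc2)cc(OCc2ccccc2)c1[C@@H](c1ccc(OCc2ccccc2)cc1)[C@@H](C)[C@H](C)Cc1ccc(OCc2ccccc2)cc1 | intermediate
18 | 3-(4-methoxyphenyl)propanoyl chloride | COc1ccc(CCC(Cl)=O)cc1 | starting material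
19 | N-methoxy-3-(4-methoxyphenyl)-N-methylpropanamide | COc1ccc(CCC(=O)N(C)OC)cc1 | intermediate
20 | [2,4,6-tris(benzyloxy)-3-[(1R,2S,3R)-1,4-bis[4-(benzyloxy)phenyl]-2,3-dimethylbutyl]phenyl]lithium | c1ccccc1COc1c([Li])c(OCc2ccccc2)cc(OCc2ccccc2)c1[C@@H](c1ccc(OCc2ccccc2)cc1)[C@@H](C)[C@H](C)Cc1ccc(OCc2ccccc2)cc1 | intermediate
21 | 1-[2,4,6-tris(benzyloxy)-3-[(1R,2S,3R)-1,4-bis[4-(benzyloxy)phenyl]-2,3-dimethylbutyl]phenyl]-3-(4-methoxyphenyl)propan-1-one | c1ccccc1COc1c(C(=O)CCc2ccc(OC)cc2)c(OCc2ccccc2)cc(OCc2ccccc2)c1[C@@H](c1ccc(OCc2ccccc2)cc1)[C@@H](C)[C@H](C)Cc1ccc(OCc2ccccc2)cc1 | intermediate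
22 | 1-[3-[(1R,2S,3R)-1,4-bis(4-hydroxyphenyl)-2,3-dimethylbutyl]-2,4,6-trihydroxyphenyl]-3-(4-methoxyphenyl)propan-1-one | COc1ccc(CCC(=O)c2c(O)cc(O)c([C@@H](c3ccc(O)cc3)[C@@H](C)[C@H](C)Cc3ccc(O)cc3)c2O)cc1 | target

## Step count and risk

Total: 13 steps. Longest linear sequence: 12 steps (steps 1–10, 12, 13); step 11 is a one-step side branch.

**Step 5 (key step).** What may go wrong: insufficient facial discrimination at the exocyclic carbon if ring B does not sit cleanly pseudoaxial; γ-deprotonation at C4 by the basic organometallic with drift of the alkene into the ring (an achiral coumarin); or 1,2-attack on the aryl ester. Fallback: the same relay from C1 run as two ring-controlled enolate alkylations, from 4 to 16, with no alkylidene at all.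
- The enolate of 4 (LiN(SiMe3)2, −78 °C) is alkylated anti to ring B with methyl bromoacetate to give methyl [(3S,4R)-5,7-bis(benzyloxy)-4-[4-(benzyloxy)phenyl]-2-oxochroman-3-yl]acetate F1.
- NaBH4 (THF/MeOH, 0 °C) reduces the activated aryl lactone but not the methyl ester, and the liberated primary alcohol closes onto the ester to give the butyrolactone (4S)-4-[(R)-[2,4-bis(benzyloxy)-6-hydroxyphenyl][4-(benzyloxy)phenyl]methyl]dihydrofuran-2(3H)-one F2.
- BnBr/K2CO3 gives the phenol ether (4S)-4-[(R)-[4-(benzyloxy)phenyl][2,4,6-tris(benzyloxy)phenyl]methyl]dihydrofuran-2(3H)-one F3.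
- Its enolate is alkylated with 8 (NaI) anti to the β-substituent, the standard trans-selective step of lignan lactone chemistry, to give (3R,4R)-3-[4-(benzyloxy)benzyl]-4-[(R)-[4-(benzyloxy)phenyl][2,4,6-tris(benzyloxy)phenyl]methyl]dihydrofuran-2(3H)-one F4.
- LiAlH4 gives (2R,3R)-2-[4-(benzyloxy)benzyl]-3-[(R)-[4-(benzyloxy)phenyl][2,4,6-tris(benzyloxy)phenyl]methyl]butane-1,4-diol F5; TsCl gives its bis(4-methylbenzenesulfonate) F6; LiEt3BH converts both CH2OTs groups into methyl and returns to the route at 16.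

**Step 4.** What may go wrong: base-promoted removal of the doubly benzylic, vinylogous C4–H of 7 followed by a prototropic shift of the exocyclic alkene into the ring, which gives an aromatic coumarin and destroys C1; formation of E/Z mixtures, where the Z isomer would invert C3 in step 5. Fallback: make the alkene by olefination instead of elimination. The enolate of 4 is C-phosphinylated with ClP(OEt)2 and oxidised (aq. H2O2) to diethyl [(4R)-5,7-bis(benzyloxy)-4-[4-(benzyloxy)phenyl]-2-oxochroman-3-yl]phosphonate F7. A Horner–Wadsworth–Emmons reaction with acetaldehyde under LiCl/iPr2NEt then forms the C=C bond at low temperature and returns to the route at 7.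

**Step 2.** What may go wrong: slow insertion of the electron-rich coumarin, whose C4 is flanked by the peri 5-benzyloxy group, so that protodeboronation of 3 and hydrolytic opening of the lactone take over. Fallback: build the C1–C1′ bond instead of the C1–ring B bond, by iminium catalysis, setting out from 3.
- Oxidative Heck coupling of 3 with acrolein (Pd(OAc)2, 2,9-dimethyl-1,10-phenanthroline, p-benzoquinone, MeCN) gives (E)-3-[4-(benzyloxy)phenyl]prop-2-enal F8.
- Friedel–Crafts addition of commercial 3,5-bis(benzyloxy)phenol to F8, catalysed by an α,α-diphenylprolinol trimethylsilyl ether (the enantiomer that gives 4R), with ring closure, gives (4R)-5,7-bis(benzyloxy)-4-[4-(benzyloxy)phenyl]chroman-2-ol F9.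
- Oxidation of the lactol (TEMPO, PhI(OAc)2) returns to the route at 4.

**Step 12.** What may go wrong: proton transfer to the hindered aryllithium 20 from the α-CH2 of 19 or from a neighbouring OCH2Ph (with anionic rearrangement of the benzyl ether), which returns 16 or rearranged material instead of ketone. Fallback: electrophilic formylation followed by nucleophilic addition, setting out from 16.
- Vilsmeier–Haack reaction (POCl3, DMF, 0 °C to rt) gives 2,4,6-tris(benzyloxy)-3-[(1R,2S,3R)-1,4-bis[4-(benzyloxy)phenyl]-2,3-dimethylbutyl]benzaldehyde F10.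
- 2-(4-Methoxyphenyl)ethylmagnesium bromide adds to give 1-[2,4,6-tris(benzyloxy)-3-[(1R,2S,3R)-1,4-bis[4-(benzyloxy)phenyl]-2,3-dimethylbutyl]phenyl]-3-(4-methoxyphenyl)propan-1-ol F11.
- Dess–Martin oxidation returns to the route at 21.

**Step 9.** What may go wrong: hydride attack at the β,β-disubstituted primary carbon is slow, so the ortho benzyloxy oxygen can displace the tosylate intramolecularly (six-membered oxonium, then loss of benzyl) and close a chroman. Fallback: a radical reduction that does not depend on SN2 by hydride, setting out from 14. I2, PPh3 and imidazole give 1,3,5-tris(benzyloxy)-2-[(1R,2S,3R)-1,4-bis[4-(benzyloxy)phenyl]-2-(iodomethyl)-3-methylbutyl]benzene F12; Bu3SnH with azobisisobutyronitrile in toluene at 80 °C reduces the C–I bond and returns to the route at 16.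

## Further compounds

F1 | step 5 | methyl [(3S,4R)-5,7-bis(benzyloxy)-4-[4-(benzyloxy)phenyl]-2-oxochroman-3-yl]acetate | O=C1Oc2cc(OCc3ccccc3)cc(OCc3ccccc3)c2[C@@H](c2ccc(OCc3ccccc3)cc2)[C@@H]1CC(=O)OC
F2 | step 5 | (4S)-4-[(R)-[2,4-bis(benzyloxy)-6-hydroxyphenyl][4-(benzyloxy)phenyl]methyl]dihydrofuran-2(3H)-one | Oc1cc(OCc2ccccc2)cc(OCc2ccccc2)c1[C@@H](c1ccc(OCc2ccccc2)cc1)[C@@H]1CC(=O)OC1
F3 | step 5 | (4S)-4-[(R)-[4-(benzyloxy)phenyl][2,4,6-tris(benzyloxy)phenyl]methyl]dihydrofuran-2(3H)-one | c1ccccc1COc1cc(OCc2ccccc2)cc(OCc2ccccc2)c1[C@@H](c1ccc(OCc2ccccc2)cc1)[C@@H]1CC(=O)OC1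
F4 | step 5 | (3R,4R)-3-[4-(benzyloxy)benzyl]-4-[(R)-[4-(benzyloxy)phenyl][2,4,6-tris(benzyloxy)phenyl]methyl]dihydrofuran-2(3H)-one | c1ccccc1COc1cc(OCc2ccccc2)cc(OCc2ccccc2)c1[C@@H](c1ccc(OCc2ccccc2)cc1)[C@@H]1[C@@H](Cc2ccc(OCc3ccccc3)cc2)C(=O)OC1
F5 | step 5 | (2R,3R)-2-[4-(benzyloxy)benzyl]-3-[(R)-[4-(benzyloxy)phenyl][2,4,6-tris(benzyloxy)phenyl]methyl]butane-1,4-diol | c1ccccc1COc1cc(OCc2ccccc2)cc(OCc2ccccc2)c1[C@@H](c1ccc(OCc2ccccc2)cc1)[C@@H](CO)[C@H](CO)Cc1ccc(OCc2ccccc2)cc1
F6 | step 5 | (2R,3R)-2-[4-(benzyloxy)benzyl]-3-[(R)-[4-(benzyloxy)phenyl][2,4,6-tris(benzyloxy)phenyl]methyl]butane-1,4-diyl bis(4-methylbenzenesulfonate) | c1ccccc1COc1cc(OCc2ccccc2)cc(OCc2ccccc2)c1[C@@H](c1ccc(OCc2ccccc2)cc1)[C@@H](COS(=O)(=O)c1ccc(C)cc1)[C@H](COS(=O)(=O)c1ccc(C)cc1)Cc1ccc(OCc2ccccc2)cc1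
F7 | step 4 | diethyl [(4R)-5,7-bis(benzyloxy)-4-[4-(benzyloxy)phenyl]-2-oxochroman-3-yl]phosphonate (C3 epimers) | CCOP(=O)(OCC)C1C(=O)Oc2cc(OCc3ccccc3)cc(OCc3ccccc3)c2[C@H]1c1ccc(OCc2ccccc2)cc1
F8 | step 2 | (E)-3-[4-(benzyloxy)phenyl]prop-2-enal | O=C/C=C/c1ccc(OCc2ccccc2)cc1
F9 | step 2 | (4R)-5,7-bis(benzyloxy)-4-[4-(benzyloxy)phenyl]chroman-2-ol (anomers) | OC1C[C@H](c2ccc(OCc3ccccc3)cc2)c2c(OCc3ccccc3)cc(OCc3ccccc3)cc2O1
F10 | step 12 | 2,4,6-tris(benzyloxy)-3-[(1R,2S,3R)-1,4-bis[4-(benzyloxy)phenyl]-2,3-dimethylbutyl]benzaldehyde | c1ccccc1COc1c(C=O)c(OCc2ccccc2)cc(OCc2ccccc2)c1[C@@H](c1ccc(OCc2ccccc2)cc1)[C@@H](C)[C@H](C)Cc1ccc(OCc2ccccc2)cc1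
F11 | step 12 | 1-[2,4,6-tris(benzyloxy)-3-[(1R,2S,3R)-1,4-bis[4-(benzyloxy)phenyl]-2,3-dimethylbutyl]phenyl]-3-(4-methoxyphenyl)propan-1-ol (carbinol epimers) | c1ccccc1COc1c(C(O)CCc2ccc(OC)cc2)c(OCc2ccccc2)cc(OCc2ccccc2)c1[C@@H](c1ccc(OCc2ccccc2)cc1)[C@@H](C)[C@H](C)Cc1ccc(OCc2ccccc2)cc1
F12 | step 9 | 1,3,5-tris(benzyloxy)-2-[(1R,2S,3R)-1,4-bis[4-(benzyloxy)phenyl]-2-(iodomethyl)-3-methylbutyl]benzene | c1ccccc1COc1cc(OCc2ccccc2)cc(OCc2ccccc2)c1[C@@H](c1ccc(OCc2ccccc2)cc1)[C@@H](CI)[C@H](C)Cc1ccc(OCc2ccccc2)cc1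
A1 | alternative 1 | 2′,4′,6′-trihydroxy-4-methoxydihydrochalcone | COc1ccc(CCC(=O)c2c(O)cc(O)cc2O)cc1
A2 | alternative 1 | 4,4′-[(2R,3R)-2,3-dimethylbutane-1,4-diyl]diphenol | Oc1ccc(C[C@@H](C)[C@H](C)Cc2ccc(O)cc2)cc1
A3 | alternative 1 | 4-[(2S,3R)-4-(4-hydroxyphenyl)-2,3-dimethylbutylidene]cyclohexa-2,5-dien-1-one | O=C1C=CC(=C[C@@H](C)[C@H](C)Cc2ccc(O)cc2)C=C1
A4 | alternative 2 | 2-[(1S,2R,3R)-1,4-bis[4-(benzyloxy)phenyl]-2,3-dimethylbutyl]-4,4,5,5-tetramethyl-1,3,2-dioxaborolane | CC1(C)OB(OC1(C)C)[C@H](c1ccc(OCc2ccccc2)cc1)[C@@H](C)[C@H](C)Cc1ccc(OCc2ccccc2)cc1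
A5 | alternative 3 | (3E,4R)-4-(4-hydroxybenzyl)-3-(4-hydroxybenzylidene)dihydrofuran-2(3H)-one | O=C1OC[C@H](Cc2ccc(O)cc2)/C1=C\c1ccc(O)cc1
A6 | alternative 3 | (3R,4R)-4-(4-hydroxybenzyl)-3-[(S)-(4-hydroxyphenyl)(2,4,6-trihydroxyphenyl)methyl]dihydrofuran-2(3H)-one | Oc1cc(O)cc(O)c1[C@H](c1ccc(O)cc1)[C@H]1C(=O)OC[C@@H]1Cc1ccc(O)cc1
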